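**Retrosynthetic overview**
1. Aplidic acid A ⇒ vinylogous HWE at C4 of the hydrindene (adds the dienoate) ⇒ C4 aldehyde ⇒ glycol cleavage of a C4 dioxolane.
2. Key disconnection: C3a–C7a and C4–C5 are cut together. The cyclopentane and the cyclohexene therefore form at the same time, in one thermal intramolecular Diels–Alder reaction of an acyclic pentaene acid that already carries the whole octadienoic acid chain.
3. The dienophile is an unactivated Z-alkene, because an activated E-dienophile would give the C4 epimer. Its single sacrificial glyceraldehyde dioxolane stereocentre controls all four ring stereocentres.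
4. Pentaene acid ⇒ Suzuki union of an E,E-chlorodiene and an E,E-dienylboronate.
5. Chlorodiene ⇒ Z-Wittig of (S)-glyceraldehyde acetonide with a hexynyl ylide, then hydrozirconation and coupling with ClCH=CHCl. Boronate ⇒ hex-5-ynoic acid plus vinyl-Bpin (Heck).

Assumption: methyl (2E)-4-(diethoxyphosphoryl)but-2-enoate is bought as a catalogue item; carboxylic acids are written neutral although they sit as carboxylate salts under basic conditions until acidic work-up.

**Step 1**
Reactants: 1 (R)-solketal, [(4R)-2,2-dimethyl-1,3-dioxolan-4-yl]methanol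
Product: 2 (4S)-2,2-dimethyl-1,3-dioxolane-4-carbaldehyde
Conditions: TEMPO (10 mol %), PhI(OAc)2 (1.1 equiv), CH2Cl2, 0 °C → rt; short-path distillation
Reagents that add atoms: none
Why: TEMPO/PhI(OAc)2 (oxoammonium) oxidation of a primary alcohol stops at the aldehyde under non-basic conditions, so the stereocentre bought with 1 is carried over unchanged (R becomes S only because CHO outranks C5).

**Step 2**
Reactants: 3 6-iodohex-1-yne
Product: 4 (hex-5-yn-1-yl)triphenylphosphonium iodide
Conditions: PPh3 (1.05 equiv), MeCN, reflux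
Reagents that add atoms: triphenylphosphine, c1ccc(cc1)P(c1ccccc1)c1ccccc1
Why: SN2 quaternisation of triphenylphosphine by an unhindered primary iodide (phosphonium salt formation) leaves the terminal alkyne untouched and creates no stereocentre.

**Step 3**
Reactants: 4 (hex-5-yn-1-yl)triphenylphosphonium iodide; 2 (4S)-2,2-dimethyl-1,3-dioxolane-4-carbaldehyde
Product: 6 (4R)-4-[(1Z)-hept-1-en-6-yn-1-yl]-2,2-dimethyl-1,3-dioxolane, via phosphorus ylide 5 (not isolated)
Conditions: NaHMDS (1.0 equiv), THF, −78 °C; then 2, −78 °C → rt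
Reagents that add atoms: none
Why: Wittig olefination with a non-stabilised ylide under lithium-free kinetic conditions should give the Z-alkene (expected about 15:1 or better with this aldehyde), the P–CH2 protons being far more acidic than the alkyne C–H and the low temperature preventing epimerisation of 2, whose stereocentre becomes C4 of 6 (R by priority change).

**Step 4**
Reactants: 6 (4R)-4-[(1Z)-hept-1-en-6-yn-1-yl]-2,2-dimethyl-1,3-dioxolane; 7 (E)-1,2-dichloroethene
Product: 9 (4R)-4-[(1Z,6E,8E)-9-chloronona-1,6,8-trien-1-yl]-2,2-dimethyl-1,3-dioxolane, via alkenylzirconocene chloride 8 (not isolated)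
Conditions: Cp2Zr(H)Cl (1.2 equiv), THF, rt, dark; then 7 (6 equiv), Pd(PPh3)4 (5 mol %), ZnCl2 (20 mol %), 45 °C
Reagents that add atoms: none
Why: Schwartz hydrozirconation adds Zr–H syn and only to the terminal alkyne (the internal Z-alkene and the acetal are inert), and the Negishi-type Pd/Zn-catalysed alkenyl–alkenyl coupling proceeds with retention at both partners, the large excess of dichloride stopping the reaction at mono-substitution to give the E,E-chlorodiene.

**Step 5**
Reactants: 10 hex-5-ynoic acid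
Product: 12 (5E)-6-iodohex-5-enoic acid, via bis-zirconocene species 11 (not isolated)
Conditions: Cp2Zr(H)Cl (2.3 equiv), THF, 0 °C → rt; I2 (1.1 equiv), 0 °C; 1 M HCl
Reagents that add atoms: iodine, II
Why: Hydrozirconation–iodinolysis, in which the first equivalent of Cp2Zr(H)Cl is consumed by the acid proton, the second adds syn to the terminal alkyne, and iodine cleaves the C–Zr bond with retention to give only the E-vinyl iodide.

**Step 6**
Reactants: 12 (5E)-6-iodohex-5-enoic acid; 13 2-ethenyl-4,4,5,5-tetramethyl-1,3,2-dioxaborolane (vinyl-Bpin)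
Product: 14 (5E,7E)-8-(4,4,5,5-tetramethyl-1,3,2-dioxaborolan-2-yl)octa-5,7-dienoic acid
Conditions: Pd(OAc)2 (5 mol %), P(o-tol)3 (10 mol %), AgOAc (1.3 equiv), MeCN, 50 °C
Reagents that add atoms: none
Why: Heck–Mizoroki reaction of the vinylboronate under silver-mediated conditions, where carbopalladation at the unsubstituted CH2 terminus and syn β-hydride elimination outrun Suzuki transfer and give the E,E-dienylboronate with the iodide geometry retained.

**Step 7**
Reactants: 9 (4R)-4-[(1Z,6E,8E)-9-chloronona-1,6,8-trien-1-yl]-2,2-dimethyl-1,3-dioxolane; 14 (5E,7E)-8-(4,4,5,5-tetramethyl-1,3,2-dioxaborolan-2-yl)octa-5,7-dienoic acid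
Product: 15 (5E,7E,9E,11E,16Z)-17-[(4R)-2,2-dimethyl-1,3-dioxolan-4-yl]heptadeca-5,7,9,11,16-pentaenoic acid
Conditions: Pd(OAc)2 (3 mol %), SPhos (6 mol %), K3PO4 (3.5 equiv), THF–H2O 10:1, 40 °C, dark, degassed; work-up at pH 4
Reagents that add atoms: none
Why: Suzuki–Miyaura alkenyl–alkenyl coupling with retention at both sp2 carbons, made possible for the conjugated C–Cl bond by the electron-rich SPhos ligand at a temperature far below that needed for cycloaddition.

**Step 8 (key step)**
Reactants: 15 (5E,7E,9E,11E,16Z)-17-[(4R)-2,2-dimethyl-1,3-dioxolan-4-yl]heptadeca-5,7,9,11,16-pentaenoic acid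
Product: 16 (5E,7E)-8-{(3aR,4R,5R,7aS)-4-[(4R)-2,2-dimethyl-1,3-dioxolan-4-yl]-2,3,3a,4,5,7a-hexahydro-1H-inden-5-yl}octa-5,7-dienoic acid
Conditions: PhMe (5 mM, degassed), BHT (10 mol %), silanised sealed tube, 185 °C, 36 h
Reagents that add atoms: none
Why: Type-1 intramolecular Diels–Alder reaction in which the three-carbon tether lets only the proximal diene (C9–C12) reach C16=C17, suprafacial addition turns the Z-alkene into cis H-3a/H-4 and the E,E-diene into cis H-5/H-7a, the branched dioxolane cannot sit under the diene so it and the tether stay exo (trans ring fusion, C4 and C5 chains trans), and A1,3 strain holds the allylic C–H in the alkene plane so that the diene is predicted to bond anti to the dioxolane CH2O arm with the small ring oxygen outside, which for the 4R acetal gives 3aR,4R,5R,7aS.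

**Step 9**
Reactants: 16 (5E,7E)-8-{(3aR,4R,5R,7aS)-4-[(4R)-2,2-dimethyl-1,3-dioxolan-4-yl]-2,3,3a,4,5,7a-hexahydro-1H-inden-5-yl}octa-5,7-dienoic acid
Product: 18 (5E,7E)-8-[(3aR,4R,5R,7aS)-4-formyl-2,3,3a,4,5,7a-hexahydro-1H-inden-5-yl]octa-5,7-dienoic acid, via vicinal diol 17 (not isolated)
Conditions: H5IO6 (1.5 equiv), EtOAc, 0 °C → rt, 1–2 h; aq. Na2S2O3 wash
Reagents that add atoms: none
Why: Periodic acid first hydrolyses the terminal acetonide and then cleaves the liberated 1,2-diol (Malaprade reaction) without touching the alkenes or the acid, and the short, cold, base-free exposure keeps the axial C4 formyl group from epimerising.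

**Step 10**
Reactants: 18 (5E,7E)-8-[(3aR,4R,5R,7aS)-4-formyl-2,3,3a,4,5,7a-hexahydro-1H-inden-5-yl]octa-5,7-dienoic acid; 19 methyl (2E)-4-(diethoxyphosphoryl)but-2-enoate
Product: 21 aplidic acid A, (5E,7E)-8-{(3aR,4R,5R,7aS)-4-[(1E,3E)-5-methoxy-5-oxopenta-1,3-dien-1-yl]-2,3,3a,4,5,7a-hexahydro-1H-inden-5-yl}octa-5,7-dienoic acid, via lithiated phosphonate 20 (not isolated)
Conditions: 19 (2.4 equiv), LiHMDS (2.3 equiv), THF, −78 °C; then 18, −78 → −20 °C; 1 M HCl to pH 3
Reagents that add atoms: none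
Why: Vinylogous Horner–Wadsworth–Emmons olefination, in which the weakly basic delocalised phosphonate anion adds to the aldehyde at low temperature faster than it enolises it, reacts at its α-carbon and eliminates to the new E-alkene while the existing E-enoate is kept, giving the E,E-dienoate with C4 intact.

**Compound list**
1 | (R)-solketal, [(4R)-2,2-dimethyl-1,3-dioxolan-4-yl]methanol | CC1(C)OC[C@H](O1)CO | starting material
2 | (4S)-2,2-dimethyl-1,3-dioxolane-4-carbaldehyde | CC1(C)OC[C@H](O1)C=O | intermediate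
3 | 6-iodohex-1-yne | C#CCCCCI | starting material
4 | (hex-5-yn-1-yl)triphenylphosphonium iodide | C#CCCCC[P+](c1ccccc1)(c1ccccc1)c1ccccc1.[I-] | intermediate
5 | (hex-5-yn-1-ylidene)triphenyl-λ5-phosphane (ylide) | C#CCCCC=P(c1ccccc1)(c1ccccc1)c1ccccc1 | intermediate
6 | (4R)-4-[(1Z)-hept-1-en-6-yn-1-yl]-2,2-dimethyl-1,3-dioxolane | CC1(C)OC[C@H](O1)/C=C\CCCC#C | intermediate
7 | (E)-1,2-dichloroethene | Cl/C=C/Cl | starting material
8 | chlorobis(cyclopentadienyl){(1E,6Z)-7-[(4R)-2,2-dimethyl-1,3-dioxolan-4-yl]hepta-1,6-dien-1-yl}zirconium | CC1(C)OC[C@H](O1)/C=C\CCC/C=C/[Zr](Cl)(C2C=CC=C2)C2C=CC=C2 | intermediate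
9 | (4R)-4-[(1Z,6E,8E)-9-chloronona-1,6,8-trien-1-yl]-2,2-dimethyl-1,3-dioxolane | CC1(C)OC[C@H](O1)/C=C\CCC/C=C/C=C/Cl | intermediate
10 | hex-5-ynoic acid | C#CCCCC(=O)O | starting material
11 | chlorozirconocene (5E)-6-(chlorozirconocenyl)hex-5-enoate | Cl[Zr](OC(=O)CCC/C=C/[Zr](Cl)(C1C=CC=C1)C1C=CC=C1)(C1C=CC=C1)C1C=CC=C1 | intermediate
12 | (5E)-6-iodohex-5-enoic acid | OC(=O)CCC/C=C/I | intermediate
13 | 2-ethenyl-4,4,5,5-tetramethyl-1,3,2-dioxaborolane | C=CB1OC(C)(C)C(C)(C)O1 | starting material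
14 | (5E,7E)-8-(4,4,5,5-tetramethyl-1,3,2-dioxaborolan-2-yl)octa-5,7-dienoic acid | OC(=O)CCC/C=C/C=C/B1OC(C)(C)C(C)(C)O1 | intermediate
15 | (5E,7E,9E,11E,16Z)-17-[(4R)-2,2-dimethyl-1,3-dioxolan-4-yl]heptadeca-5,7,9,11,16-pentaenoic acid | CC1(C)OC[C@H](O1)/C=C\CCC/C=C/C=C/C=C/C=C/CCCC(=O)O | intermediate
16 | (5E,7E)-8-{(3aR,4R,5R,7aS)-4-[(4R)-2,2-dimethyl-1,3-dioxolan-4-yl]-2,3,3a,4,5,7a-hexahydro-1H-inden-5-yl}octa-5,7-dienoic acid | CC1(C)OC[C@H](O1)[C@@H]2[C@@H]3CCC[C@H]3C=C[C@H]2/C=C/C=C/CCCC(=O)O | intermediate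
17 | (5E,7E)-8-{(3aR,4R,5R,7aS)-4-[(1R)-1,2-dihydroxyethyl]-2,3,3a,4,5,7a-hexahydro-1H-inden-5-yl}octa-5,7-dienoic acid | OC[C@H](O)[C@@H]1[C@@H]2CCC[C@H]2C=C[C@H]1/C=C/C=C/CCCC(=O)O | intermediate
18 | (5E,7E)-8-[(3aR,4R,5R,7aS)-4-formyl-2,3,3a,4,5,7a-hexahydro-1H-inden-5-yl]octa-5,7-dienoic acid | O=C[C@@H]1[C@@H]2CCC[C@H]2C=C[C@H]1/C=C/C=C/CCCC(=O)O | intermediate
19 | methyl (2E)-4-(diethoxyphosphoryl)but-2-enoate | CCOP(=O)(C/C=C/C(=O)OC)OCC | starting material
20 | lithium salt of the α-carbanion of 19 | [Li+].CCOP(=O)([CH-]/C=C/C(=O)OC)OCC | intermediate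
21 | aplidic acid A | COC(=O)/C=C/C=C/[C@@H]1[C@@H]2CCC[C@H]2C=C[C@H]1/C=C/C=C/CCCC(=O)O | target

**Total step count:** 10. **Longest linear sequence:** 7 (steps 1, 3, 4, 7, 8, 9, 10).

**Three steps most likely to fail**

**Step 8.** The dienophile is unactivated, so the cyclisation may be slow. The exo/endo ratio and the sense of facial selectivity rest on a steric model and are not proven.
- The fallback gives up substrate control. It sets out from 15 and comes back at 18.
- The dioxolane of 15 is cleaved first with H5IO6 to give (5E,7E,9E,11E,16Z)-18-oxooctadeca-5,7,9,11,16-pentaenoic acid F1.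
- A MacMillan imidazolidinone salt isomerises it through the iminium ion to (5E,7E,9E,11E,16E)-18-oxooctadeca-5,7,9,11,16-pentaenoic acid F2.
- The same catalyst cyclises F2 at or below room temperature by an endo-selective iminium-catalysed intramolecular Diels–Alder reaction. The catalyst enantiomer is chosen to give the 3aR,5R,7aS series.
- The product is the C4 epimer (5E,7E)-8-[(3aR,4S,5R,7aS)-4-formyl-2,3,3a,4,5,7a-hexahydro-1H-inden-5-yl]octa-5,7-dienoic acid F3.
- Catalytic DBU equilibrates F3 at C4. A conformational estimate puts the two epimers close in energy. Chromatography with recycling of the unwanted epimer delivers 18.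

**Step 7.** The alkenyl chloride may react sluggishly, and the tetraene is fragile. The fallback reverses the polarity of the union and uses an iodide. It sets out from 6 and 14 and comes back at 15.
- Compound 6 is hydrozirconated to 8 and quenched with iodine to give (4R)-4-[(1Z,6E)-7-iodohepta-1,6-dien-1-yl]-2,2-dimethyl-1,3-dioxolane F4.
- A Heck reaction of F4 with 13 gives (4R)-2,2-dimethyl-4-[(1Z,6E,8E)-9-(4,4,5,5-tetramethyl-1,3,2-dioxaborolan-2-yl)nona-1,6,8-trien-1-yl]-1,3-dioxolane F5.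
- In parallel, 14 is iododeboronated with retention (NaOMe, then ICl) to (5E,7E)-8-iodoocta-5,7-dienoic acid F6.
- A room-temperature Suzuki coupling of F5 with F6 (Pd(PPh3)4, aqueous base) gives 15.

**Step 10.** The axial α-stereogenic aldehyde could epimerise under the anionic conditions, or the new alkene could form with poor E/Z selectivity. The fallback replaces the one anionic olefination by two base-free Wittig reactions with stabilised ylides. It sets out from 18 and comes back at 21.
- Ph3P=CHCHO in toluene converts 18 into (5E,7E)-8-{(3aR,4R,5R,7aS)-4-[(1E)-3-oxoprop-1-en-1-yl]-2,3,3a,4,5,7a-hexahydro-1H-inden-5-yl}octa-5,7-dienoic acid F7.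
- Ph3P=CHCO2Me in CH2Cl2 then converts F7 into 21.

**Further compounds**
F1 | step 8 | (5E,7E,9E,11E,16Z)-18-oxooctadeca-5,7,9,11,16-pentaenoic acid | O=C/C=C\CCC/C=C/C=C/C=C/C=C/CCCC(=O)O
F2 | step 8 | (5E,7E,9E,11E,16E)-18-oxooctadeca-5,7,9,11,16-pentaenoic acid | O=C/C=C/CCC/C=C/C=C/C=C/C=C/CCCC(=O)O
F3 | step 8 | (5E,7E)-8-[(3aR,4S,5R,7aS)-4-formyl-2,3,3a,4,5,7a-hexahydro-1H-inden-5-yl]octa-5,7-dienoic acid | O=C[C@H]1[C@@H]2CCC[C@H]2C=C[C@H]1/C=C/C=C/CCCC(=O)O
F4 | step 7 | (4R)-4-[(1Z,6E)-7-iodohepta-1,6-dien-1-yl]-2,2-dimethyl-1,3-dioxolane | CC1(C)OC[C@H](O1)/C=C\CCC/C=C/I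
F5 | step 7 | (4R)-2,2-dimethyl-4-[(1Z,6E,8E)-9-(4,4,5,5-tetramethyl-1,3,2-dioxaborolan-2-yl)nona-1,6,8-trien-1-yl]-1,3-dioxolane | CC1(C)OC[C@H](O1)/C=C\CCC/C=C/C=C/B2OC(C)(C)C(C)(C)O2
F6 | step 7 | (5E,7E)-8-iodoocta-5,7-dienoic acid | OC(=O)CCC/C=C/C=C/I
F7 | step 10 | (5E,7E)-8-{(3aR,4R,5R,7aS)-4-[(1E)-3-oxoprop-1-en-1-yl]-2,3,3a,4,5,7a-hexahydro-1H-inden-5-yl}octa-5,7-dienoic acid | O=C/C=C/[C@@H]1[C@@H]2CCC[C@H]2C=C[C@H]1/C=C/C=C/CCCC(=O)O
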